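The only stereocentre, C3, is (R) in the target (priorities C2 > C1′ > C4 > H), and the route is built to deliver that configuration.

Everything rests on cutting the C3–C1′ bond between the chroman (rings A/C) and the pyran-fused B ring. C3, the only stereocentre, is the homobenzylic carbon of ring C; drawn as a 2H-chromene, C3=C4 is a cyclic styrene conjugated to ring A. A rhodium-catalysed asymmetric hydroarylation of chromene 8 with arylboronic acid 18 puts the B-ring aryl on C3 and a proton on benzylic C4: one operation joins the two fully functionalised halves, sets C3 (R) from a flat, achiral precursor under ligand control and completes the isoflavan skeleton. Only removal of two silyl groups follows.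

Key step: step 10

Assumptions: vinyltriphenylphosphonium bromide and tert-butyl 2-methylbut-3-en-2-yl carbonate are taken as purchasable reagents; the (R)-ligand in step 10 is chosen by analogy with the enone 1,4-addition model, and its antipode is used if a first run shows the opposite sense of induction.

**Ring A/C fragment (steps 1–5)**

Step 1
Reactants: 1 2,4,6-trihydroxybenzaldehyde
Product: 2 2,6-dihydroxy-4-[(triisopropylsilyl)oxy]benzaldehyde
Conditions: TIPSCl (1.0 equiv), imidazole, DMF, 0 °C
Reagents that add atoms: chlorotriisopropylsilane CC(C)[Si](Cl)(C(C)C)C(C)C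
Why: The 4-OH para to the formyl group is the most acidic and least hindered hydroxyl and is not engaged in the hydrogen bond to the carbonyl, so the bulky silyl chloride should react there (regioselective O-silylation).

Step 2
Reactants: 2 2,6-dihydroxy-4-[(triisopropylsilyl)oxy]benzaldehyde
Product: 4 7-[(triisopropylsilyl)oxy]-2H-chromen-5-ol, via phosphorus ylide 3 (not isolated)
Conditions: NaH (2.1 equiv), vinyltriphenylphosphonium bromide (1.05 equiv), THF/DMF, 0 → 65 °C; AcOH quench
Reagents that add atoms: vinyltriphenylphosphonium bromide C=C[P+](c1ccccc1)(c1ccccc1)c1ccccc1.[Br-]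
Why: Oxa-Michael addition of a phenoxide to the vinylphosphonium salt gives ylide 3, which closes C3=C4 by intramolecular Wittig reaction on the ortho aldehyde (Schweizer chromene synthesis); the two ortho hydroxyls of 2 are equivalent by symmetry, so one chromene results, and the second equivalent of base keeps the other phenol from protonating the ylide.

Step 3
Reactants: 4 7-[(triisopropylsilyl)oxy]-2H-chromen-5-ol
Product: 5 5-[(2-methylbut-3-en-2-yl)oxy]-7-[(triisopropylsilyl)oxy]-2H-chromene
Conditions: Pd(PPh3)4 (5 mol%), tert-butyl 2-methylbut-3-en-2-yl carbonate, 4 Å MS, THF, 0 °C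
Reagents that add atoms: tert-butyl 2-methylbut-3-en-2-yl carbonate C=CC(C)(C)OC(=O)OC(C)(C)C
Why: In this Tsuji–Trost O-allylation the phenoxide should attack the more substituted terminus of the 1,1-dimethyl-π-allyl palladium complex under kinetic control at low temperature, giving the tertiary (reverse-prenyl) aryl ether.

Step 4
Reactants: 5 5-[(2-methylbut-3-en-2-yl)oxy]-7-[(triisopropylsilyl)oxy]-2H-chromene
Product: 7 6-(3-methylbut-2-en-1-yl)-7-[(triisopropylsilyl)oxy]-2H-chromen-5-ol, via Claisen dienone 6 (not isolated)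
Conditions: toluene, 110 °C, sealed tube
Reagents that add atoms: none
Why: The aromatic Claisen rearrangement delivers the allyl unit with inversion (a normal prenyl group) to C6, the only ortho carbon of O5 that bears hydrogen (the other is the ring-fusion carbon C4a), and dienone 6 tautomerises to the phenol, so the prenyl position is fixed without a regiochemical choice.

Step 5
Reactants: 7 6-(3-methylbut-2-en-1-yl)-7-[(triisopropylsilyl)oxy]-2H-chromen-5-ol
Product: 8 5-methoxy-6-(3-methylbut-2-en-1-yl)-7-[(triisopropylsilyl)oxy]-2H-chromene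
Conditions: MeI, K2CO3, acetone, 50 °C
Reagents that add atoms: iodomethane CI
Why: Williamson O-methylation of the single free phenol; the aryl triisopropylsilyl ether and both alkenes should tolerate carbonate in acetone.

**Ring B fragment (steps 6–9)**

Step 6
Reactants: 9 4-bromobenzene-1,3-diol
Product: 10 2-bromo-5-[(triisopropylsilyl)oxy]phenol
Conditions: TIPSCl (1.0 equiv), imidazole, DMF, −20 → 0 °C
Reagents that add atoms: chlorotriisopropylsilane CC(C)[Si](Cl)(C(C)C)C(C)C
Why: The bulky silyl chloride should discriminate for the unhindered hydroxyl para to bromine over the hydroxyl flanked by bromine (sterically controlled O-silylation).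

Step 7
Reactants: 10 2-bromo-5-[(triisopropylsilyl)oxy]phenol
Product: 11 1-bromo-2-[(2-methylbut-3-yn-2-yl)oxy]-4-[(triisopropylsilyl)oxy]benzene
Conditions: 3-chloro-3-methylbut-1-yne, DBU, CuCl2·2H2O (cat.), MeCN, 0 °C
Reagents that add atoms: 3-chloro-3-methylbut-1-yne C#CC(C)(C)Cl
Why: Copper-catalysed propargylic etherification of phenols with a tertiary propargylic chloride proceeds at 0 °C and suits acidic ortho-halophenols, while the silyl ether is untouched by DBU.

Step 8
Reactants: 11 1-bromo-2-[(2-methylbut-3-yn-2-yl)oxy]-4-[(triisopropylsilyl)oxy]benzene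
Product: 15 8-bromo-2,2-dimethyl-5-[(triisopropylsilyl)oxy]-2H-chromene, via allenyl dienone 12 (not isolated), via allenylphenol 13 (not isolated), via quinone methide 14 (not isolated)
Conditions: o-xylene, 140 °C
Reagents that add atoms: none
Why: Propargyl aryl ether Claisen rearrangement, enolisation, 1,5-hydrogen shift and oxa-6π electrocyclisation build the 2,2-dimethylpyran ring; bromine blocks one ortho position, so the ring can only close onto the carbon between the two oxygens.

Step 9
Reactants: 15 8-bromo-2,2-dimethyl-5-[(triisopropylsilyl)oxy]-2H-chromene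
Product: 18 {2,2-dimethyl-5-[(triisopropylsilyl)oxy]-2H-chromen-8-yl}boronic acid, via aryllithium 16 (not isolated), via lithium triisopropoxyborate 17 (not isolated)
Conditions: n-BuLi, THF, −78 °C; B(OiPr)3, −78 °C → rt; 1 M HCl to pH 5, 0 °C
Reagents that add atoms: triisopropyl borate CC(C)OB(OC(C)C)OC(C)C; water O
Why: Bromine–lithium exchange at −78 °C is faster than any reaction at the chromene alkene, the silyloxy group is para to lithium and cannot migrate, and borate trapping followed by mild hydrolysis should give the boronic acid.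

**Fragment union and end game (steps 10–11)**

Step 10
Reactants: 8 5-methoxy-6-(3-methylbut-2-en-1-yl)-7-[(triisopropylsilyl)oxy]-2H-chromene; 18 {2,2-dimethyl-5-[(triisopropylsilyl)oxy]-2H-chromen-8-yl}boronic acid
Product: 19 (3R)-3-{2,2-dimethyl-5-[(triisopropylsilyl)oxy]-2H-chromen-8-yl}-5-methoxy-6-(3-methylbut-2-en-1-yl)-7-[(triisopropylsilyl)oxy]-3,4-dihydro-2H-chromene
Conditions: 18 (2.5 equiv), [Rh(OH)((R)-segphos)]2 (5 mol% Rh), 1,4-dioxane/H2O 10:1, 80 °C
Reagents that add atoms: none
Why: Transmetalation of 18 to the hydroxorhodium(I)–bisphosphine gives an aryl–Rh species that adds syn across C3=C4 of 8 with the aryl on C3 and Rh on benzylic C4 (η3-benzyl), and protonolysis by water forms the C4–H bond and regenerates Rh–OH. The closest known reaction type is the Rh-catalysed asymmetric hydroarylation of cyclic alkenes such as 2H-chromenes and 3-pyrrolines with arylboron reagents. No ring is closed; the new stereocentre C3 is set in the insertion, where the C2-symmetric bisphosphine selects the alkene face (catalyst control on a prochiral, achiral substrate). Regioselectivity (aryl to C3, not C4) is secured by the benzylic stabilisation of Rh at C4 next to ring A, and hydroarylation instead of a Heck-type alkene is secured by the ring, which leaves no syn β-hydrogen on C3. Chemoselectivity among three alkenes is needed: the unhindered cis-disubstituted C3=C4 of 8 should insert far faster than the trisubstituted, unconjugated prenyl alkene and than the chromene alkene of 18, whose C3 is shielded by the quaternary C2. An excess of 18 offsets competing protodeboronation.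

Step 11
Reactants: 19 (3R)-3-{2,2-dimethyl-5-[(triisopropylsilyl)oxy]-2H-chromen-8-yl}-5-methoxy-6-(3-methylbut-2-en-1-yl)-7-[(triisopropylsilyl)oxy]-3,4-dihydro-2H-chromene
Product: 20 (3R)-3-(5-hydroxy-2,2-dimethyl-2H-chromen-8-yl)-5-methoxy-6-(3-methylbut-2-en-1-yl)-3,4-dihydro-2H-chromen-7-ol
Conditions: TBAF, AcOH, THF, 0 °C → rt
Reagents that add atoms: none
Why: Fluoride cleaves both aryl silyl ethers under buffered, non-acidic conditions, so the ortho-prenyl phenol cannot cyclise, the chromene alkene is untouched and the non-acidic C3 stereocentre is not at risk.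

**Compound list**

1 | 2,4,6-trihydroxybenzaldehyde | O=Cc1c(O)cc(O)cc1O | starting material
2 | 2,6-dihydroxy-4-[(triisopropylsilyl)oxy]benzaldehyde | O=Cc1c(O)cc(O[Si](C(C)C)(C(C)C)C(C)C)cc1O | intermediate
3 | {2-[2-formyl-3-hydroxy-5-(triisopropylsilyloxy)phenoxy]ethylidene}triphenylphosphorane (phosphorus ylide, present as its sodium phenoxide, drawn as the phenol) | O=Cc1c(O)cc(O[Si](C(C)C)(C(C)C)C(C)C)cc1OCC=P(c1ccccc1)(c1ccccc1)c1ccccc1 | intermediate (not isolated)
4 | 7-[(triisopropylsilyl)oxy]-2H-chromen-5-ol | Oc1cc(O[Si](C(C)C)(C(C)C)C(C)C)cc2OCC=Cc12 | intermediate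
5 | 5-[(2-methylbut-3-en-2-yl)oxy]-7-[(triisopropylsilyl)oxy]-2H-chromene | C=CC(C)(C)Oc1cc(O[Si](C(C)C)(C(C)C)C(C)C)cc2OCC=Cc12 | intermediate
6 | 6-(3-methylbut-2-en-1-yl)-7-[(triisopropylsilyl)oxy]-2H-chromen-5(6H)-one (Claisen dienone) | O=C1C(CC=C(C)C)C(O[Si](C(C)C)(C(C)C)C(C)C)=CC2=C1C=CCO2 | intermediate (not isolated)
7 | 6-(3-methylbut-2-en-1-yl)-7-[(triisopropylsilyl)oxy]-2H-chromen-5-ol | CC(C)=CCc1c(O)c2C=CCOc2cc1O[Si](C(C)C)(C(C)C)C(C)C | intermediate
8 | 5-methoxy-6-(3-methylbut-2-en-1-yl)-7-[(triisopropylsilyl)oxy]-2H-chromene | COc1c(CC=C(C)C)c(O[Si](C(C)C)(C(C)C)C(C)C)cc2OCC=Cc12 | intermediate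
9 | 4-bromobenzene-1,3-diol (4-bromoresorcinol) | Oc1ccc(Br)c(O)c1 | starting material
10 | 2-bromo-5-[(triisopropylsilyl)oxy]phenol | Oc1cc(O[Si](C(C)C)(C(C)C)C(C)C)ccc1Br | intermediate
11 | 1-bromo-2-[(2-methylbut-3-yn-2-yl)oxy]-4-[(triisopropylsilyl)oxy]benzene | C#CC(C)(C)Oc1cc(O[Si](C(C)C)(C(C)C)C(C)C)ccc1Br | intermediate
12 | 2-bromo-6-(3-methylbuta-1,2-dien-1-yl)-5-[(triisopropylsilyl)oxy]cyclohexa-2,4-dien-1-one (allenyl dienone) | O=C1C(Br)=CC=C(O[Si](C(C)C)(C(C)C)C(C)C)C1C=C=C(C)C | intermediate (not isolated)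
13 | 6-bromo-2-(3-methylbuta-1,2-dien-1-yl)-3-[(triisopropylsilyl)oxy]phenol (allenylphenol) | CC(C)=C=Cc1c(O)c(Br)ccc1O[Si](C(C)C)(C(C)C)C(C)C | intermediate (not isolated)
14 | 2-bromo-6-(3-methylbut-2-en-1-ylidene)-5-[(triisopropylsilyl)oxy]cyclohexa-2,4-dien-1-one (ortho-quinone methide) | O=C1C(Br)=CC=C(O[Si](C(C)C)(C(C)C)C(C)C)C1=CC=C(C)C | intermediate (not isolated)
15 | 8-bromo-2,2-dimethyl-5-[(triisopropylsilyl)oxy]-2H-chromene | CC1(C)C=Cc2c(O[Si](C(C)C)(C(C)C)C(C)C)ccc(Br)c2O1 | intermediate
16 | {2,2-dimethyl-5-[(triisopropylsilyl)oxy]-2H-chromen-8-yl}lithium | [Li]c1ccc(O[Si](C(C)C)(C(C)C)C(C)C)c2C=CC(C)(C)Oc12 | intermediate (not isolated)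
17 | lithium {2,2-dimethyl-5-[(triisopropylsilyl)oxy]-2H-chromen-8-yl}tri(propan-2-yloxy)borate | [Li+].CC(C)O[B-](OC(C)C)(OC(C)C)c1ccc(O[Si](C(C)C)(C(C)C)C(C)C)c2C=CC(C)(C)Oc12 | intermediate (not isolated)
18 | {2,2-dimethyl-5-[(triisopropylsilyl)oxy]-2H-chromen-8-yl}boronic acid | OB(O)c1ccc(O[Si](C(C)C)(C(C)C)C(C)C)c2C=CC(C)(C)Oc12 | intermediate
19 | (3R)-3-{2,2-dimethyl-5-[(triisopropylsilyl)oxy]-2H-chromen-8-yl}-5-methoxy-6-(3-methylbut-2-en-1-yl)-7-[(triisopropylsilyl)oxy]-3,4-dihydro-2H-chromene | COc1c(CC=C(C)C)c(O[Si](C(C)C)(C(C)C)C(C)C)cc2c1C[C@H](c1ccc(O[Si](C(C)C)(C(C)C)C(C)C)c3c1OC(C)(C)C=C3)CO2 | intermediate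
20 | (3R)-3-(5-hydroxy-2,2-dimethyl-2H-chromen-8-yl)-5-methoxy-6-(3-methylbut-2-en-1-yl)-3,4-dihydro-2H-chromen-7-ol | COc1c(CC=C(C)C)c(O)cc2c1C[C@H](c1ccc(O)c3c1OC(C)(C)C=C3)CO2 | target

**Step count**

Total step count: 11
Longest linear sequence: 7 steps (steps 1–5, 10 and 11); the B-ring branch (steps 6–9) joins at step 10.

**Steps most likely to fail, with fallbacks**

Step 10. Insertion into the electron-rich, peri-methoxy-substituted alkene of 8 may be slower than protodeboronation of the ortho-alkoxy boronic acid, and facial selectivity may erode with the ortho-substituted aryl group. The fallback forms the same bond without boron and without asymmetric induction, setting out from 8 and aryl bromide 15. A palladium-catalysed reductive Heck hydroarylation (Pd(OAc)2, phosphine ligand, HCO2Na, DMF, 80 °C) should add the aryl group to C3 and hydride to benzylic C4. This gives the racemic bis-silyl isoflavan, rac-3-{2,2-dimethyl-5-[(triisopropylsilyl)oxy]-2H-chromen-8-yl}-5-methoxy-6-(3-methylbut-2-en-1-yl)-7-[(triisopropylsilyl)oxy]-3,4-dihydro-2H-chromene F1. Preparative chromatography on a chiral stationary phase then separates the enantiomers; the (3R) enantiomer is 19, where the route is rejoined, and the (3S)-bis-silyl isoflavan F2 is set aside.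

Step 2. The second phenol may quench the ylide, the phenoxide-deactivated aldehyde may resist the intramolecular Wittig closure, and the para-formyl silyl ether may be lost under the basic conditions. The fallback builds the pyran ring by olefin metathesis instead, setting out from 2. Mono-allylation (allyl bromide, K2CO3, acetone; the second hydroxyl stays locked in the hydrogen bond to the aldehyde) should give 2-(allyloxy)-6-hydroxy-4-[(triisopropylsilyl)oxy]benzaldehyde F3. Wittig methylenation (Ph3P=CH2, 2.2 equiv, THF, 0 °C) should give 3-(allyloxy)-2-ethenyl-5-[(triisopropylsilyl)oxy]phenol F4. Ring-closing metathesis (Grubbs II, CH2Cl2, 40 °C), with no prenyl group yet present to compete, closes C3=C4 and returns the route at 4.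

Step 3. The tertiary π-allyl ether may isomerise under palladium to the linear prenyl ether, or the phloroglucinol-type ring may be C-allylated. The fallback installs the tertiary ether as an alkyne and reduces it, setting out from 4. Copper-catalysed O-alkylation with 3-chloro-3-methylbut-1-yne (DBU, CuCl2 cat., MeCN, 0 °C) should give 5-[(2-methylbut-3-yn-2-yl)oxy]-7-[(triisopropylsilyl)oxy]-2H-chromene F5. Lindlar semihydrogenation (Pd/CaCO3/Pb, quinoline, H2, EtOAc) of the terminal alkyne then returns the route at 5.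

Further compounds
F1 | step 10 | rac-3-{2,2-dimethyl-5-[(triisopropylsilyl)oxy]-2H-chromen-8-yl}-5-methoxy-6-(3-methylbut-2-en-1-yl)-7-[(triisopropylsilyl)oxy]-3,4-dihydro-2H-chromene | COc1c(CC=C(C)C)c(O[Si](C(C)C)(C(C)C)C(C)C)cc2c1CC(c1ccc(O[Si](C(C)C)(C(C)C)C(C)C)c3c1OC(C)(C)C=C3)CO2
F2 | step 10 | (3S)-3-{2,2-dimethyl-5-[(triisopropylsilyl)oxy]-2H-chromen-8-yl}-5-methoxy-6-(3-methylbut-2-en-1-yl)-7-[(triisopropylsilyl)oxy]-3,4-dihydro-2H-chromene | COc1c(CC=C(C)C)c(O[Si](C(C)C)(C(C)C)C(C)C)cc2c1C[C@@H](c1ccc(O[Si](C(C)C)(C(C)C)C(C)C)c3c1OC(C)(C)C=C3)CO2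
F3 | step 2 | 2-(allyloxy)-6-hydroxy-4-[(triisopropylsilyl)oxy]benzaldehyde | O=Cc1c(O)cc(O[Si](C(C)C)(C(C)C)C(C)C)cc1OCC=C
F4 | step 2 | 3-(allyloxy)-2-ethenyl-5-[(triisopropylsilyl)oxy]phenol | C=Cc1c(O)cc(O[Si](C(C)C)(C(C)C)C(C)C)cc1OCC=C
F5 | step 3 | 5-[(2-methylbut-3-yn-2-yl)oxy]-7-[(triisopropylsilyl)oxy]-2H-chromene | C#CC(C)(C)Oc1cc(O[Si](C(C)C)(C(C)C)C(C)C)cc2OCC=Cc12
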